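At 25.0 min the winter run still held 12.4 % of its substrate and target had stopped rising, so I took the partner for the limiting reagent, lost by a first-order route of its own while the substrate's forms captured it.

| setting | noon | summer | winter | blue | red | green |
|---|---|---|---|---|---|---|
| substrate | 0.30 M | 0.15 M | 0.60 M | 0.30 M | 0.30 M | 0.30 M (fed, over 15 min) |
| partner | 1 equiv | 1 equiv | 1 equiv | 1.00 equiv | 1.00 equiv (fed, over 15 min) | 1.00 equiv |
| remark | run made earlier | run made earlier | run made earlier | everything together at the start | all else is in the flask from the start; the feed brings no volume worth counting | all else is in the flask from the start; the feed brings no volume worth counting |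
| time |  |  |  | 25 min | 25 min | 25 min |

| run | time / min | target / % | substrate / % |
|---|---|---|---|
| noon | 1.33 | 4.2 | 51.6 |
| noon | 2.50 | 6.3 | 35.0 |
| noon | 4.00 | 8.8 | 25.1 |
| noon | 8.00 | 10.9 | 18.4 |
| noon | 15.0 | 9.6 | 15.7 |
| summer | 5.00 | 6.6 | 26.3 |
| summer | 10.0 | 8.4 | 20.4 |
| summer | 15.0 | 7.4 | 18.6 |
| summer | 20.0 | 7.1 | 19.3 |
| summer | 25.0 | 7.8 | 19.7 |
| winter | 2.00 | 8.2 | 33.5 |
| winter | 6.00 | 12.3 | 15.6 |
| winter | 12.0 | 12.2 | 13.2 |
| winter | 20.0 | 11.7 | 13.4 |
| winter | 25.0 | 11.3 | 12.4 |

(scatter of a reading: 0.5 percentage points)

- the best flask by amount of target, in percent of the substrate charged; "all alike" if 1.5 percentage points covers them all (blue / red / green / all alike)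
- amount of target at the end, in percent of the substrate charged, blue
- amount of target at the end, in percent of the substrate charged, red
- amount of target at the end, in percent of the substrate charged, green

- steps that have been proposed: substrate <-> tautomer; substrate + partner -> isomer of the product A; partner + tautomer -> target; partner -> decomposed reagent; target <-> isomer of the product B

I wrote target as y = Yc/(c + h), with c the substrate charged and Y the ceiling on y. Far below h, the curve makes y follow c, the form expected where capture is pseudo-first-order and loses to that loss, and winter over summer comes to 4.00. Far above h, the curve stands at Y, the form expected where capture wins, and the ratio is one. The real flasks lay between. Late target averaged 7.68 % in summer and 11.9 % in winter, a ratio of 1.55. That gave h = 0.134 M, the crossover concentration, a fitted constant of the curve marking the charge at which it stands midway to Y, and Y = 14.5 %, both as readings.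

For blue, which is noon's recipe, I reckoned 10.0 %; noon's 10.9 % and 9.6 % were not used and bracket it. The rule covers flasks charged together, so I put no number on red or green.

The forecast named red as best, with blue 9.2 %, red 13.5 % and green 3.5 %, since in red “partner arrives after tautomer has built up”.

Red ended at 21.9 %, 8.4 percentage points above the forecast, with blue at 10.1 % and green at 2.39 %, so red was best.

    substrate ⇌ tautomer (K = 3.00, k = 0.00600 s⁻¹)
    substrate + partner → isomer of the product A (k = 0.0130 M⁻¹ s⁻¹)
    partner + tautomer → target (k = 0.0230 M⁻¹ s⁻¹)
    partner → decomposed reagent (k = 0.00730 s⁻¹)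
    target ⇌ isomer of the product B (K = 0.400, k = 0.0150 s⁻¹)

Red held 8.49 % of isomer of the product A at 25.0 min, where blue held 20.7 %. Put through h, red's number means a ceiling of 31.6 %. At 0.51 M of substrate, on red's recipe otherwise, that ceiling gave 25.0 %, and the flask gave 27.6 %.

The earlier runs and the new flask are simulated with made-up constants, and the scatter is random.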